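1. I asked where the substrate goes.

| flask | substrate | coupling partner | remark | time |
|---|---|---|---|---|
| alpha | 0.20 M | 0.20 M | run made earlier |  |
| epsilon | 0.20 M | 0.40 M | run made earlier |  |
| winter | 0.20 M | 0.240 M |  | 15 h |
| dawn | 0.20 M | 0.480 M |  | 15 h |

| run | time / h | target / % | substrate / % |
|---|---|---|---|
| alpha | 0.417 | 1.0 | 95.6 |
| alpha | 1.00 | 2.7 | 94.8 |
| alpha | 2.00 | 6.1 | 87.9 |
| alpha | 3.00 | 10.4 | 80.1 |
| alpha | 5.00 | 12.5 | 73.0 |
| alpha | 6.00 | 13.9 | 65.5 |
| alpha | 8.00 | 17.5 | 59.0 |
| epsilon | 0.417 | 2.4 | 96.6 |
| epsilon | 1.00 | 8.5 | 90.7 |
| epsilon | 2.00 | 11.5 | 82.3 |
| epsilon | 3.00 | 15.2 | 73.8 |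
| epsilon | 5.00 | 25.2 | 61.4 |
| epsilon | 6.00 | 27.4 | 56.6 |
| epsilon | 8.00 | 31.4 | 48.9 |

(readings scatter by 1 percentage point)

* which of the two there is more of at the end, winter (target / side product)
* which of the two there is more of at the end, dawn (target / side product)
* how much target is there at the end, in percent of the substrate charged: winter
* how much target is there at the end, in percent of the substrate charged: dawn

- what was read earlier has a scatter of 1 percentage point, one standard deviation

2. I turned the partner first. At the last readings target stood at 17.5 % in alpha and 31.4 % in epsilon, and side product, reckoned as what was missing from the balance, at 23.5 % and 19.7 %, so I took the ratio of the two rates as partner concentration over a fixed level, with substrate cancelling. Each target uses one partner, so the ratio integrates in closed form: side product formed = level × ln(partner charged / partner left). The last alpha reading gave 0.244 M and the last epsilon reading 0.231 M. I kept their mean, 0.238 M, as the even level: the partner concentration at which both routes run equally fast. It is the inverse of a selectivity factor.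

3. The winter charge of 0.240 M stood about at the even level, and partner falls as it is used, so I expected side product to lead in winter. The dawn charge of 0.480 M was twice that level, so I expected target to lead at dawn.

4. Then I turned the time. Going to 15 h should add to both products along the same curve, leaving my expected order unchanged.

5. The forecast said side product for winter with 30 % target, “giving about 30% target and 34% side product, a close call”, and target for dawn with 50 % target.

6. Winter gave 27.8 % target and 35.1 % side product; dawn gave 46.5 % and 28.9 %. From the 17.5 % target of the alpha run, dawn's partner alone gave 36.6 %, the time alone 23.9 %, and both 46.5 %. The two products came level at a partner charge of 0.302 M, above the winter charge and below the dawn charge.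

    substrate + coupling partner ⇌ target (K = 9.20 M⁻¹, k = 0.170 M⁻¹ h⁻¹)
    substrate → side product (k = 0.0380 h⁻¹)

7. With 77 % of its partner left, winter reckons to 31.3 % side product by the even level, and the flask held 35.1 %. The neighbouring flask is winter with 0.96 M of partner instead, above the even level: with 86 % of its partner left, the rule gives 18.0 % side product. That flask held 67.4 % target and 20.6 % side product.

All runs come from a simulation from invented constants; noise was put on by code.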